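A small charge of free catalyst, 0.110 % of the substrate, goes into Friday's flask and into Sunday's, and the two differ in temperature.

common to all: substrate 0.42 M; free catalyst 0.46 mM

|  | temperature | remark | time |
|---|---|---|---|
| Friday's | 70 °C | the very flask that is asked about, followed so far |  |
| Sunday's | 76 °C | run made earlier |  |
| flask | 70 °C |  | 8.0 h |

| run | time / h | target / % | substrate / % |
|---|---|---|---|
| Friday's | 0.667 | 20.9 | 59.6 |
| Friday's | 1.00 | 23.7 | 51.0 |
| Friday's | 2.00 | 23.0 | 38.4 |
| Friday's | 3.00 | 20.1 | 32.3 |
| Friday's | 5.00 | 16.2 | 27.1 |
| Friday's | 8.00 | 12.9 | 23.4 |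
| Sunday's | 0.667 | 21.2 | 47.3 |
| Sunday's | 1.00 | 19.9 | 40.2 |
| Sunday's | 2.00 | 14.1 | 31.4 |
| Sunday's | 3.00 | 11.6 | 25.6 |
| Sunday's | 5.00 | 9.5 | 23.1 |
| Sunday's | 8.00 | 9.3 | 21.3 |

(scatter of a reading: 0.5 percentage points)

- what is taken out of target is counted as made
- the earlier runs were read with a standard deviation of 0.5 percentage points
- additions bring no volume worth counting

- midnight: at 8.0 h add free catalyst, 100 % of the amount charged, then wait 4.0 h
- dusk: at 8.0 h take out 90 % of the target then present, then wait 4.0 h
- winter: change nothing and wait 4.0 h more
- autumn: at 8.0 h raise the temperature by 25 K, then wait 4.0 h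

1. target, in percent of the substrate first charged, at 8.0 h
2. the remedy with the largest gain of target, or "none" below 2 percentage points (midnight / dusk / winter / autumn / none)
3. target present, with what was taken out counted in, in percent of the substrate first charged, after dusk
4. target present, with what was taken out counted in, in percent of the substrate first charged, after winter

Both runs slow down, yet they end apart: Sunday's flask stops lower in target, 9.3 % against 12.9 %, with substrate at 21.3 % against 23.4 %. So I compare them through one number. Friday's flask has a closing ratio of 0.551, meaning target over substrate, as fractions of the charge, at the last reading, and Sunday's flask has 0.437. Sunday's ratio was 0.411 at 5.00 h, so it holds within the scatter, and I read it as a balance between substrate and target, which is thermodynamic control. Friday's ratio was 0.598 at 5.00 h, so Friday's flask may still be coming down to its balance. Heat lowers that balance, and I take this, with the lower substrate, as the reason that the hotter flask ends with less target.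

For Friday's flask I commit to the reading at 8.0 h, 12.9 %. If substrate sinks as far as Sunday's, waiting leaves 11.7 %, my low end for winter. Dusk takes out 11.6 % and leaves 24.7 % as substrate and target together. If that pool splits again at the closing ratio, it gives 8.77 % of target, and I reckon there is time for it, since Friday's target reached 20.9 % by 0.667 h. My total is 20.4 %. Heat lowers the ratio and more catalyst moves no balance, so I pick dusk.

The forecast gives 13 %, dusk, 15 % after dusk and 11 % after winter, holding that “the catalyst is dying or being inhibited”, and my dusk figure stands higher.

The flask gives 13.4 %, with dusk best by 8.4 percentage points, 21.7 % after dusk and 12.2 % after winter.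

    substrate ⇌ target (K = 0.550, k = 0.0100 min⁻¹, Ea = 118 kJ mol⁻¹, ΔH = −39.0 kJ mol⁻¹)
    substrate ⇌ isomer of the product (K = 3.10, k = 0.00660 min⁻¹, Ea = 113 kJ mol⁻¹, ΔH = 5.00 kJ mol⁻¹)
    free catalyst → spent catalyst (k = 0.0680 min⁻¹, Ea = 104 kJ mol⁻¹)
    (constants at 70 °C)

At 8.0 h in this flask, target returns to substrate at 104 % of the rate at which it forms, and the ratio stands at 0.571. The slowest mode of this flask as it stands at 8.00 h has a half-life of 2.00 h, a quarter of the time run. Carrying 0.551 and 0.437 on in equal steps of temperature gives 0.308 for a flask kept at 85 °C. On its 22 % of substrate that means 6.62 % of target, and at 8.00 h that flask holds 6.68 %.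

The readings were generated by integration for an exercise, and the scatter is random.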